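## Retrosynthetic overview

1. Ring C is cut at O1–C2: the target comes from the open 2',4',6',4-tetrahydroxychalcone by an enantioselective 6-endo oxa-Michael ring closure (C–O bond, sets C2 as S, last step).
2. The chalcone Cα=Cβ bond comes from a Claisen–Schmidt condensation of a ring A methyl ketone (phloroacetophenone, two phenols as THP ethers) with a ring B aldehyde (phenol as THP ether).
3. The ring B aryl–CH2 bond comes from 3-bromo-4-hydroxybenzaldehyde and an (E)-allylic acetate (one-pot borylation and allyl–aryl Suzuki–Miyaura coupling).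
4. The tertiary alcohol C–O bond comes from Markovnikov hydration of the distal alkene of geranyl acetate.
5. Ring order: rings A and B are bought as arenes; ring C is the only ring built and it closes last.

In step 7 the pipecolic acid-derived ligand L, accessible in either hand, is used as the enantiomer that gives the 2S product; the first run settles the choice. The 2S configuration is confirmed by chiral HPLC and by the CD curve (positive band near 330 nm, negative near 290 nm).

Ligand L: the C2-symmetric N,N'-dioxide 1,1'-(propane-1,3-diyl)bis{2-[(2,6-diisopropylphenyl)carbamoyl]piperidine 1-oxide} (hand not drawn), SMILES CC(C)c1cccc(C(C)C)c1NC(=O)C1CCCC[N+]1([O-])CCC[N+]1([O-])CCCCC1C(=O)Nc1c(C(C)C)cccc1C(C)C.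

Note: every THP acetal carbon is racemic. Compounds 5, 6, 7, 9, 10 and 11 are carried as mixtures of acetal epimers, and these centres disappear in step 6.

## Route

Step 1
Reactants: 1 geranyl acetate [(2E)-3,7-dimethylocta-2,6-dien-1-yl acetate]
Product: 3 (2E)-7-hydroxy-3,7-dimethyloct-2-en-1-yl acetate, via alkylmercury acetate 2 (not isolated)
Conditions: Hg(OAc)2 (1.05 equiv), THF/H2O 1:1, rt, 45 min; then NaBH4, 1 M NaOH, 0 °C, 5 min
Reagents that add atoms: water, O
Why: Oxymercuration–demercuration (Markovnikov hydration): divalent mercury adds to the electron-rich distal trisubstituted alkene because the 2,3-alkene is deactivated by the allylic acetoxy group, water opens the mercurinium ion at the tertiary carbon, and NaBH4 replaces Hg by H, so no stereocentre remains and the E-alkene is untouched.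

Step 2
Reactants: 4 3-bromo-4-hydroxybenzaldehyde
Product: 5 3-bromo-4-(tetrahydro-2H-pyran-2-yloxy)benzaldehyde
Conditions: 3,4-dihydro-2H-pyran (2 equiv), PPTS (5 mol %), CH2Cl2, rt
Reagents that add atoms: 3,4-dihydro-2H-pyran, C1=COCCC1
Why: Tetrahydropyranylation (acid-catalysed addition of the phenol to the enol ether) gives a mixed acetal that is stable to base and to palladium and is removable later under buffer-strength acid.

Step 3
Reactants: 5 3-bromo-4-(tetrahydro-2H-pyran-2-yloxy)benzaldehyde; 3 (2E)-7-hydroxy-3,7-dimethyloct-2-en-1-yl acetate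
Product: 7 3-[(2E)-7-hydroxy-3,7-dimethyloct-2-en-1-yl]-4-(tetrahydro-2H-pyran-2-yloxy)benzaldehyde, via arylboronic pinacol ester 6 (not isolated)
Conditions: B2pin2 (1.05 equiv), KOAc, Pd(dppf)Cl2 (3 mol %), 1,4-dioxane, 85 °C; then 3 (1.2 equiv), K3PO4, H2O, 65 °C
Reagents that add atoms: none
Why: Miyaura borylation followed in the same pot by a Suzuki–Miyaura allyl–aryl coupling, in which zerovalent palladium ionises the allylic acetate, the arylboronate transmetalates and reductive elimination places the aryl group on the unhindered CH2 terminus, while the E geometry is kept because scrambling would need the tertiary σ-allyl and the free tertiary alcohol and aldehyde are inert.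

Step 4
Reactants: 8 2,4,6-trihydroxyacetophenone [1-(2,4,6-trihydroxyphenyl)ethan-1-one]
Product: 9 1-[2-hydroxy-4,6-bis(tetrahydro-2H-pyran-2-yloxy)phenyl]ethan-1-one
Conditions: 3,4-dihydro-2H-pyran (3 equiv), PPTS (10 mol %), CH2Cl2, rt
Reagents that add atoms: 3,4-dihydro-2H-pyran, C1=COCCC1
Why: Tetrahydropyranylation protects the two free phenols, while the third ortho-OH stays free because its hydrogen bond to the ketone makes it unreactive, as is usual for o-hydroxyacetophenones.

Step 5
Reactants: 9 1-[2-hydroxy-4,6-bis(tetrahydro-2H-pyran-2-yloxy)phenyl]ethan-1-one; 7 3-[(2E)-7-hydroxy-3,7-dimethyloct-2-en-1-yl]-4-(tetrahydro-2H-pyran-2-yloxy)benzaldehyde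
Product: 11 (2E)-1-[2-hydroxy-4,6-bis(tetrahydro-2H-pyran-2-yloxy)phenyl]-3-{3-[(2E)-7-hydroxy-3,7-dimethyloct-2-en-1-yl]-4-(tetrahydro-2H-pyran-2-yloxy)phenyl}prop-2-en-1-one, via aldol adduct 10 (not isolated)
Conditions: KOH (50 % aq., 10 equiv), EtOH, rt, 36 h; aq. NH4Cl work-up
Reagents that add atoms: none
Why: Claisen–Schmidt condensation (crossed aldol addition of the methyl ketone enolate to the non-enolisable aldehyde, then E1cB loss of water) gives the thermodynamic E-enone, and the THP ethers, the tertiary alcohol and the side-chain alkene are inert to hydroxide.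

Step 6
Reactants: 11 the tris-THP chalcone of step 5
Product: 12 (2E)-3-{4-hydroxy-3-[(2E)-7-hydroxy-3,7-dimethyloct-2-en-1-yl]phenyl}-1-(2,4,6-trihydroxyphenyl)prop-2-en-1-one
Conditions: PPTS (0.3 equiv), EtOH, 45 °C, 5 h
Reagents that add atoms: none
Why: Acid-catalysed transacetalisation (ethanolysis of the three aryl THP ethers) frees the phenols under acid too weak to protonate the trisubstituted alkene, ionise the tertiary alcohol or close the chalcone, which stays open in the absence of base.

Step 7
Reactants: 12 (2E)-3-{4-hydroxy-3-[(2E)-7-hydroxy-3,7-dimethyloct-2-en-1-yl]phenyl}-1-(2,4,6-trihydroxyphenyl)prop-2-en-1-one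
Product: 13 (2S)-5,7-dihydroxy-2-{4-hydroxy-3-[(2E)-7-hydroxy-3,7-dimethyloct-2-en-1-yl]phenyl}-2,3-dihydro-4H-chromen-4-one (CNP0161524.1)
Conditions: Ni(acac)2 (10 mol %), ligand L (11 mol %, enantiomer giving (2S)-13, pre-complexed), 4 Å molecular sieves, EtOAc, 0 °C, 24 h; 5 % aq. citric acid work-up
Reagents that add atoms: none
Why: Proposed new method: a chelation-organised enantioselective 6-endo-trig oxa-Michael ring closure of an unprotected 2',6'-dihydroxychalcone, in which one ortho-phenol and the ketone of 12 displace one acetylacetonate from the divalent nickel centre of Ni(acac)2·L to give a flat six-membered phenoxide–ketone chelate that lowers the enone LUMO and holds C-β beside the other, unbound ortho-OH, the released acetylacetonate deprotonates that OH and then protonates the nickel enolate at C-3, one 2,6-diisopropylanilide arm of L screens one face of the chelate so that the O1–C2 bond forms on the open face and sets C-2 as S, and the product, bound as its 5-oxido-4-keto chelate, is displaced by fresh 12; the closest known reaction type is the chiral N,N'-dioxide–Ni(acac)2-catalysed intramolecular oxa-Michael addition of α-ester-activated 2'-hydroxychalcones to flavanones, and the new element is that the substrate's own phenol–ketone pair serves as the two-point binding handle on a chalcone that otherwise closes only racemically with base.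

## Compound list

1 | geranyl acetate, (2E)-3,7-dimethylocta-2,6-dien-1-yl acetate | C/C(=C\COC(C)=O)CCC=C(C)C | starting material
2 | (2E)-6-(acetoxymercurio)-7-hydroxy-3,7-dimethyloct-2-en-1-yl acetate (racemic at C6, not isolated) | C/C(=C\COC(C)=O)CCC([Hg]OC(C)=O)C(C)(C)O | intermediate
3 | (2E)-7-hydroxy-3,7-dimethyloct-2-en-1-yl acetate | C/C(=C\COC(C)=O)CCCC(C)(C)O | intermediate
4 | 3-bromo-4-hydroxybenzaldehyde | O=Cc1ccc(O)c(Br)c1 | starting material
5 | 3-bromo-4-(tetrahydro-2H-pyran-2-yloxy)benzaldehyde (racemic acetal carbon) | O=Cc1ccc(OC2CCCCO2)c(Br)c1 | intermediate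
6 | 4-(tetrahydro-2H-pyran-2-yloxy)-3-(4,4,5,5-tetramethyl-1,3,2-dioxaborolan-2-yl)benzaldehyde (racemic acetal carbon, not isolated) | O=Cc1ccc(OC2CCCCO2)c(B2OC(C)(C)C(C)(C)O2)c1 | intermediate
7 | 3-[(2E)-7-hydroxy-3,7-dimethyloct-2-en-1-yl]-4-(tetrahydro-2H-pyran-2-yloxy)benzaldehyde (racemic acetal carbon) | C/C(=C\Cc1cc(C=O)ccc1OC1CCCCO1)CCCC(C)(C)O | intermediate
8 | 2,4,6-trihydroxyacetophenone, 1-(2,4,6-trihydroxyphenyl)ethan-1-one | CC(=O)c1c(O)cc(O)cc1O | starting material
9 | 1-[2-hydroxy-4,6-bis(tetrahydro-2H-pyran-2-yloxy)phenyl]ethan-1-one (acetal epimer mixture) | CC(=O)c1c(O)cc(OC2CCCCO2)cc1OC1CCCCO1 | intermediate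
10 | 3-hydroxy-1-[2-hydroxy-4,6-bis(tetrahydro-2H-pyran-2-yloxy)phenyl]-3-{3-[(2E)-7-hydroxy-3,7-dimethyloct-2-en-1-yl]-4-(tetrahydro-2H-pyran-2-yloxy)phenyl}propan-1-one (racemic carbinol, acetal epimer mixture, not isolated) | C/C(=C\Cc1cc(C(O)CC(=O)c2c(O)cc(OC3CCCCO3)cc2OC2CCCCO2)ccc1OC1CCCCO1)CCCC(C)(C)O | intermediate
11 | (2E)-1-[2-hydroxy-4,6-bis(tetrahydro-2H-pyran-2-yloxy)phenyl]-3-{3-[(2E)-7-hydroxy-3,7-dimethyloct-2-en-1-yl]-4-(tetrahydro-2H-pyran-2-yloxy)phenyl}prop-2-en-1-one (acetal epimer mixture) | C/C(=C\Cc1cc(/C=C/C(=O)c2c(O)cc(OC3CCCCO3)cc2OC2CCCCO2)ccc1OC1CCCCO1)CCCC(C)(C)O | intermediate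
12 | (2E)-3-{4-hydroxy-3-[(2E)-7-hydroxy-3,7-dimethyloct-2-en-1-yl]phenyl}-1-(2,4,6-trihydroxyphenyl)prop-2-en-1-one | C/C(=C\Cc1cc(/C=C/C(=O)c2c(O)cc(O)cc2O)ccc1O)CCCC(C)(C)O | intermediate
13 | (2S)-5,7-dihydroxy-2-{4-hydroxy-3-[(2E)-7-hydroxy-3,7-dimethyloct-2-en-1-yl]phenyl}-2,3-dihydro-4H-chromen-4-one | C/C(=C\Cc1cc([C@@H]2CC(=O)c3c(O)cc(O)cc3O2)ccc1O)CCCC(C)(C)O | target

## Step count and risks

Total step count: 7. Longest linear sequence: 5 steps (4 → 5 → 7 → 11 → 12 → 13; the arm from 1 is equally long).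

**First risk, step 3.** The telescoped borylation and allyl–aryl coupling may suffer from slow ionisation of the trisubstituted allylic acetate, some E/Z erosion, or borylation of the acetate by leftover B2pin2. The fallback sets out from 3 and 5 and comes back at 7, and replaces the palladium coupling by an SN2 alkylation of an arylcopper. Acetate 3 is methanolysed (K2CO3, MeOH) to (2E)-3,7-dimethyloct-2-ene-1,7-diol F1. Its primary allylic hydroxyl alone is brominated under Appel conditions (CBr4, PPh3, CH2Cl2, −20 °C) to (2E)-8-bromo-2,6-dimethyloct-6-en-2-ol F2. F2 is deprotonated at −78 °C with LiN(SiMe3)2 to its lithium alkoxide F3. In a second flask the aldehyde of 5 is masked with LiN(Me)CH2CH2NMe2 (from the amine and n-BuLi, THF, −20 °C) as the lithium α-amino alkoxide F4. F4 undergoes bromine–lithium exchange with n-BuLi at −78 °C to the aryllithium F5, which is transmetalated with CuBr·SMe2 to the arylcopper F6. F6 displaces the primary bromide of F3 without allylic transposition and with the E geometry kept, giving the dilithium salt F7. Aqueous NH4Cl work-up releases the aldehyde and the alcohol, which is 7.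

**Second risk, step 6.** The unmasked 2',6'-dihydroxychalcone may start to close racemically during deprotection or on silica. The fallback sets out from 11 and comes back at 13, and closes the ring before the phenols are unmasked. The single free 2'-OH of 11 is cyclised by amine-base and hydrogen-bond-donor organocatalysis (quinine- or quinidine-derived bifunctional squaramide, 10 mol %, toluene, rt; whichever catalyst leads to the 2S series). This gives (2S)-2-{3-[(2E)-7-hydroxy-3,7-dimethyloct-2-en-1-yl]-4-(tetrahydro-2H-pyran-2-yloxy)phenyl}-5,7-bis(tetrahydro-2H-pyran-2-yloxy)-2,3-dihydro-4H-chromen-4-one F8. F8 has no free 5-OH and cannot ring-open, and PPTS, EtOH, 45 °C then removes the three THP groups to give 13.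

**Third risk, step 7 (the new ring closure).** The ee may be low, or turnover slow because the product binds nickel as strongly as the substrate. The fallback uses known chemistry, sets out from 12 and comes back at 13. Chalcone 12 is closed without stereocontrol by the classical NaOAc, EtOH, reflux cyclisation to racemic 5,7-dihydroxy-2-{4-hydroxy-3-[(2E)-7-hydroxy-3,7-dimethyloct-2-en-1-yl]phenyl}-2,3-dihydro-4H-chromen-4-one F9. The enantiomers are separated by preparative chiral SFC on an amylose tris(3,5-dimethylphenylcarbamate) phase, giving 13 and the (2R)-enantiomer F10. F10 is recycled by ring opening in cold aqueous KOH and acidification, which returns 12.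

## Further compounds

F1 | step 3 | (2E)-3,7-dimethyloct-2-ene-1,7-diol | C/C(=C\CO)CCCC(C)(C)O
F2 | step 3 | (2E)-8-bromo-2,6-dimethyloct-6-en-2-ol | C/C(=C\CBr)CCCC(C)(C)O
F3 | step 3 | lithium (2E)-8-bromo-2,6-dimethyloct-6-en-2-olate | C/C(=C\CBr)CCCC(C)(C)O[Li]
F4 | step 3 | lithium [3-bromo-4-(tetrahydro-2H-pyran-2-yloxy)phenyl]{[2-(dimethylamino)ethyl](methyl)amino}methanolate | CN(C)CCN(C)C(O[Li])c1ccc(OC2CCCCO2)c(Br)c1
F5 | step 3 | lithium {[2-(dimethylamino)ethyl](methyl)amino}[3-lithio-4-(tetrahydro-2H-pyran-2-yloxy)phenyl]methanolate | CN(C)CCN(C)C(O[Li])c1ccc(OC2CCCCO2)c([Li])c1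
F6 | step 3 | lithium [3-cuprio-4-(tetrahydro-2H-pyran-2-yloxy)phenyl]{[2-(dimethylamino)ethyl](methyl)amino}methanolate | CN(C)CCN(C)C(O[Li])c1ccc(OC2CCCCO2)c([Cu])c1
F7 | step 3 | dilithium salt of the coupled α-amino alkoxide and tertiary alkoxide (precursor of 7 before work-up) | C/C(=C\Cc1cc(C(O[Li])N(C)CCN(C)C)ccc1OC1CCCCO1)CCCC(C)(C)O[Li]
F8 | step 6 | (2S)-2-{3-[(2E)-7-hydroxy-3,7-dimethyloct-2-en-1-yl]-4-(tetrahydro-2H-pyran-2-yloxy)phenyl}-5,7-bis(tetrahydro-2H-pyran-2-yloxy)-2,3-dihydro-4H-chromen-4-one | C/C(=C\Cc1cc([C@@H]2CC(=O)c3c(OC4CCCCO4)cc(OC4CCCCO4)cc3O2)ccc1OC1CCCCO1)CCCC(C)(C)O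
F9 | step 7 | racemic 5,7-dihydroxy-2-{4-hydroxy-3-[(2E)-7-hydroxy-3,7-dimethyloct-2-en-1-yl]phenyl}-2,3-dihydro-4H-chromen-4-one | C/C(=C\Cc1cc(C2CC(=O)c3c(O)cc(O)cc3O2)ccc1O)CCCC(C)(C)O
F10 | step 7 | (2R)-5,7-dihydroxy-2-{4-hydroxy-3-[(2E)-7-hydroxy-3,7-dimethyloct-2-en-1-yl]phenyl}-2,3-dihydro-4H-chromen-4-one | C/C(=C\Cc1cc([C@H]2CC(=O)c3c(O)cc(O)cc3O2)ccc1O)CCCC(C)(C)O
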